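The number to carry is 1.57, the early gain. It is the pseudo-first-order constant of substrate in the alpha run up to its first reading, 0.439 d⁻¹, over the constant from that reading to the third, 0.280 d⁻¹, a stretch that holds the 30% conversion asked about. Substrate goes to target over a carrier charged in spent form, with salt in the second phase as partner.

| setting | epsilon | alpha | flask |
|---|---|---|---|
| substrate | 0.80 M | 0.80 M | 0.80 M |
| salt in the second phase | 1.3 M | 3 M | 2.00 M |
| spent carrier | 40 mM | 40 mM | 40 mM |
| remark | run made earlier | run made earlier |  |
| volume of the second phase over the first |  |  | 1.0 |

| run | time / d | target / % | substrate / % |
|---|---|---|---|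
| epsilon | 1.67 | 35 | 66 |
| epsilon | 3.00 | 47 | 49 |
| epsilon | 5.00 | 63 | 36 |
| epsilon | 6.00 | 67 | 32 |
| epsilon | 8.00 | 77 | 24 |
| alpha | 0.625 | 25 | 76 |
| alpha | 1.25 | 36 | 65 |
| alpha | 2.50 | 53 | 45 |
| alpha | 4.00 | 67 | 36 |
| alpha | 8.00 | 83 | 13 |

(each reading ± 1.5 percentage points)

- factor on the rate of making target when 30% of the substrate are converted if spent carrier is charged twice over
- factor on the rate when 30% of the substrate are converted if spent carrier is charged at 200 mM instead

- charges count per volume of the first phase; a concentration in a rate is the amount of a species over the volume of its own phase; every rate counts per litre of the first phase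
- the earlier runs hold the two phases in the same ratio of volumes as the flask asked about
- no earlier run changes the charge of spent carrier; that part of a forecast is a guess

There are two ways to the factors. The first takes the statistical case as the zero of the scale: at a given conversion each carrier works like any other, so the rate follows the charge, with factors of 2 and 5.00 and an early gain of 1.

The second reads the alpha constants against the clock. From the third reading to the last the constant is 0.226 d⁻¹, so it drops more between the first two stretches, by 0.159 d⁻¹, than between the last two, by 0.0540 d⁻¹. I read this as a working share of carrier that falls with time.

Here the ways part. Substrate passes 70.0% of its charge between 0.625 d and 1.25 d in the alpha run, and before 1.67 d in the epsilon run, and the flask's salt lies between theirs. At proportional speed, a flask with 200 mM of spent carrier arrives by 0.334 d, earlier than the alpha run's first reading. It therefore still works on the early constant, while the flask at 40 mM stands on the later one. So the proportional way cheats: it treats equal conversion as equal age.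

My reckoning for 200 mM is 5.00 times the early gain, 7.85. At proportional speed the doubled flask arrives between 0.312 d and 0.835 d, bounds on either side of the end of that first stretch. That span places it on neither constant, so I give it half the excess gain, 2.57. Both are extrapolations, since no run changes the charge.

The forecast gives 1.9 (1.4 to 2) and 4.3 (2.3 to 5), lower than this reckoning, and notes: “Carrier order is untested, so the ranges are wide”.

The flask gives 2.40 for the doubled charge and 7.25 at 200 mM.

    spent carrier + salt in the second phase ⇌ fresh carrier + spent salt in the second phase (K = 0.200, k = 1.80 L mol⁻¹ h⁻¹)
    substrate + fresh carrier → target + spent carrier (k = 1.00 L mol⁻¹ h⁻¹)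
    fresh carrier ⇌ dormant form (K = 2.10, k = 0.120 h⁻¹)

Fresh carrier and dormant form relax with a half-life of 0.163 d, shorter than the 1.02 d the flask at 40 mM takes to reach 30% conversion. Per unit of charge, the doubled flask shows 1.20 against the 1.29 reckoned from the early gain, and the flask at 200 mM shows 1.45 against the early gain of 1.57.

The readings are simulated with constants of no real substance; noise was put on by code.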